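**Plan**

- Retrosynthetic cuts, in flavonol numbering: first the sulfate S–O bond and the four benzyl C–O bonds, then C3–O and O1–C2 of ring C (back to a 2'-hydroxychalcone), then C4a–C8a of ring A, and last C4–C4a and C5–C6 of the unfolded chain.
- Feature used: ring A carries oxygen on C5, C7 and C8a in the 1,3,5-pattern of phloroglucinol, the acyl carbon C4 on C4a and a fourth oxygen on C6. A 3,5,7-triketo ester with an alkoxy group on its central carbon gives exactly this ring when its C6 adds to the ester carbon.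
- Forward order: the chain is joined by two polyanion acylations (acetyl, then the cinnamoyl unit that brings ring B), and ring A is closed by the Claisen folding. The three new phenols are then told apart, ring C is closed through the one free ortho phenol, C3 is oxygenated and sulfated, and the benzyl groups are removed.
- Stereochemistry: the target has no stereocentre. The E double bond comes from the Horner–Wadsworth–Emmons step and ends inside ring C; the racemic centres that appear on the way (chain C4, the cyclic trione, the flavone epoxide) are all erased.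

Key step: step 4

Remark: the sulfate monoesters of the last two steps are written as free hydrogen sulfates, as in the target SMILES. At the bench each would be kept as its potassium salt (K+-form cation-exchange resin after sulfation, which also removes pyridine that slows benzyl hydrogenolysis), and the final compound set free on an H+-form sulfonic acid resin.

Locants: the open chain is numbered C1 (ester carbon) to C9 (aryl-bearing carbon); primed locants refer to the ketone-bearing ring of the chalcones.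

**Route**

Step 1
Reactants: 1 4-(benzyloxy)benzaldehyde; 2 diethyl {2-[methoxy(methyl)amino]-2-oxoethyl}phosphonate
Product: 3 (2E)-3-[4-(benzyloxy)phenyl]-N-methoxy-N-methylprop-2-enamide
Conditions: NaH, THF, 0 °C → rt
Reagents that add atoms: none
Why: Horner–Wadsworth–Emmons olefination of an aromatic aldehyde with a stabilised amide phosphonate should give the E-configured unsaturated N-methoxy-N-methylamide under the usual thermodynamic control.

Step 2
Reactants: 4 ethyl 4-(benzyloxy)-3-oxobutanoate; 5 N-methoxy-N-methylacetamide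
Product: 6 ethyl 4-(benzyloxy)-3,5-dioxohexanoate (racemic, largely enolised)
Conditions: LiN(iPr)2 (2.2 equiv), THF, −78 °C; then 5, −78 → 0 °C; aq HCl
Reagents that add atoms: none
Why: γ-Acylation of a β-keto ester dianion, in which the second, more basic carbanion at the benzyloxy-bearing C4 attacks the N-methoxy-N-methylamide, a donor that transfers its acetyl group only once.

Step 3
Reactants: 6 ethyl 4-(benzyloxy)-3,5-dioxohexanoate; 3 (2E)-3-[4-(benzyloxy)phenyl]-N-methoxy-N-methylprop-2-enamide
Product: 7 ethyl (8E)-4-(benzyloxy)-9-[4-(benzyloxy)phenyl]-3,5,7-trioxonon-8-enoate (racemic, enolisable at C4)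
Conditions: LiN(iPr)2 (3.3 equiv), THF, −78 → 0 °C; then 3, −78 → −20 °C; aq HCl
Reagents that add atoms: none
Why: Terminal acylation of a 3,5-diketo ester trianion, in which the last-formed and most nucleophilic carbanion at the C6 methyl group adds 1,2 to the amide carbonyl of 3 and the N-methoxy-N-methylamide again delivers a single acyl group.

Step 4
Reactants: 7 ethyl (8E)-4-(benzyloxy)-9-[4-(benzyloxy)phenyl]-3,5,7-trioxonon-8-enoate
Product: 9 (2E)-1-[3-(benzyloxy)-2,4,6-trihydroxyphenyl]-3-[4-(benzyloxy)phenyl]prop-2-en-1-one, via 2-acyl-4-(benzyloxy)cyclohexane-1,3,5-trione 8 (not isolated)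
Conditions: Mg(OMe)2 (5 equiv), MeOH, 25–45 °C; then cold 1 M HCl, product used at once
Reagents that add atoms: none
Why: Proposed new method: Mg(OMe)2 is expected to bind the 3,5,7-tricarbonyl array of 7 as a chelated polyenolate in which the C6 methylene between the C5 and C7 carbonyls is the most acidic carbon, so that its carbanion adds to the ester carbonyl C1, ethoxide leaves (intramolecular Claisen condensation) and the C4a–C8a bond is formed. Ring A closes in a 6-exo-trig acylation (6-enolendo-exo-trig in the enolate sense), and trione 8 then enolises irreversibly to the benzene-1,3,5-triol of 9, chain C1, C6 and C4 becoming C8a, C4a and C6 of the flavonol. The closest known reaction type is the magnesium methoxide-mediated Claisen cyclisation of unsubstituted 3,5,7-triketo esters to acylphloroglucinols, the laboratory counterpart of chalcone synthase; a chain with an alkoxy group on C4 has not been folded in this way. No stereocentre is created, the racemic centre at chain C4 is erased on aromatisation and the E double bond is not involved. The step needs C-acylation from C6 to win over aldol closure of C2 onto the C7 carbonyl (which would give a resorcylate) and over O-acylation by the C5 enol oxygen (a 4-hydroxy-2-pyranone); chelation as enolate and conjugation with the styryl group make C7 the poorest electrophile of the chain, and lactone formation is reversible under methoxide whereas aromatisation is not.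

Step 5
Reactants: 9 (2E)-1-[3-(benzyloxy)-2,4,6-trihydroxyphenyl]-3-[4-(benzyloxy)phenyl]prop-2-en-1-one
Product: 10 (2E)-1-[3-(benzyloxy)-2-hydroxy-4,6-bis(methoxymethoxy)phenyl]-3-[4-(benzyloxy)phenyl]prop-2-en-1-one
Conditions: MOMCl (2.2 equiv), iPr2NEt, CH2Cl2, 0 °C
Reagents that add atoms: chloromethyl methyl ether, COCCl
Why: Williamson-type etherification under amine base should take the non-chelated 4'-hydroxyl and then the 6'-hydroxyl that has only a ring hydrogen as neighbour, while the 2'-hydroxyl wedged between the ketone and the benzyloxy group stays hydrogen-bonded, the pattern generally seen in partial alkylation of 3-alkoxy-2,4,6-trihydroxyaryl ketones.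

Step 6
Reactants: 10 (2E)-1-[3-(benzyloxy)-2-hydroxy-4,6-bis(methoxymethoxy)phenyl]-3-[4-(benzyloxy)phenyl]prop-2-en-1-one
Product: 11 (2E)-1-[2,3-bis(benzyloxy)-4,6-bis(methoxymethoxy)phenyl]-3-[4-(benzyloxy)phenyl]prop-2-en-1-one
Conditions: BnBr, K2CO3, (n-Bu)4NI (cat.), DMF, 50 °C
Reagents that add atoms: benzyl bromide, BrCc1ccccc1
Why: Williamson benzylation of the remaining chelated phenol under more forcing conditions, in which the irreversible O-alkylation outruns any reversible oxa-Michael closure of the phenoxide and the methoxymethyl acetals are inert to carbonate.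

Step 7
Reactants: 11 (2E)-1-[2,3-bis(benzyloxy)-4,6-bis(methoxymethoxy)phenyl]-3-[4-(benzyloxy)phenyl]prop-2-en-1-one
Product: 12 (2E)-1-[2,3-bis(benzyloxy)-4,6-dihydroxyphenyl]-3-[4-(benzyloxy)phenyl]prop-2-en-1-one
Conditions: 3 M HCl, MeOH/THF, 45 °C
Reagents that add atoms: none
Why: Acid-catalysed acetal cleavage (transfer of the methoxymethyl groups to methanol) leaves the benzyl ethers and the enone intact and makes the 6'-hydroxyl, the one next to the ring hydrogen, the only phenol ortho to the ketone.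

Step 8
Reactants: 12 (2E)-1-[2,3-bis(benzyloxy)-4,6-dihydroxyphenyl]-3-[4-(benzyloxy)phenyl]prop-2-en-1-one
Product: 13 (2E)-1-[2,3,4-tris(benzyloxy)-6-hydroxyphenyl]-3-[4-(benzyloxy)phenyl]prop-2-en-1-one
Conditions: BnBr (1.05 equiv), K2CO3, acetone, 40 °C
Reagents that add atoms: benzyl bromide, BrCc1ccccc1
Why: Selective Williamson benzylation of the more acidic, non-chelated 4'-hydroxyl with one equivalent of halide, the 6'-hydroxyl being held in a hydrogen bond to the ketone.

Step 9
Reactants: 13 (2E)-1-[2,3,4-tris(benzyloxy)-6-hydroxyphenyl]-3-[4-(benzyloxy)phenyl]prop-2-en-1-one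
Product: 14 5,6,7-tris(benzyloxy)-2-[4-(benzyloxy)phenyl]-4H-chromen-4-one
Conditions: I2 (10 mol %), DMSO, 120 °C
Reagents that add atoms: none
Why: Iodine-catalysed oxidative cyclisation of a 2'-hydroxychalcone in DMSO (oxa-Michael closure and dehydrogenation, DMSO as terminal oxidant) closes ring C through the only free phenol, so O1 is bonded to the carbon whose neighbour carries the ring hydrogen and the 5,6,7-oxygenation pattern is fixed.

Step 10
Reactants: 14 5,6,7-tris(benzyloxy)-2-[4-(benzyloxy)phenyl]-4H-chromen-4-one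
Product: 16 5,6,7-tris(benzyloxy)-2-[4-(benzyloxy)phenyl]-3-hydroxy-4H-chromen-4-one, via flavone 2,3-epoxide 15 (not isolated)
Conditions: DMDO, acetone/CH2Cl2, 0 °C → rt; then p-TsOH (cat.), CH2Cl2, rt
Reagents that add atoms: dimethyldioxirane, CC1(C)OO1
Why: Dioxirane epoxidation of the C2=C3 enol ether double bond of a fully etherified flavone, followed by acid-catalysed opening of epoxide 15 with loss of the C3 proton, is the standard flavone-to-flavonol oxidation, and both racemic centres of 15 vanish in 16.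

Step 11
Reactants: 16 5,6,7-tris(benzyloxy)-2-[4-(benzyloxy)phenyl]-3-hydroxy-4H-chromen-4-one
Product: 17 5,6,7-tris(benzyloxy)-2-[4-(benzyloxy)phenyl]-4-oxo-4H-chromen-3-yl hydrogen sulfate
Conditions: SO3·pyridine (5 equiv), pyridine, 50 °C
Reagents that add atoms: sulfur trioxide–pyridine complex, [O-]S(=O)(=O)[n+]1ccccc1
Why: O-Sulfation of the only free hydroxyl, the acidic enolic 3-OH, with the pyridine complex of sulfur trioxide.

Step 12
Reactants: 17 5,6,7-tris(benzyloxy)-2-[4-(benzyloxy)phenyl]-4-oxo-4H-chromen-3-yl hydrogen sulfate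
Product: 18 5,6,7-trihydroxy-2-(4-hydroxyphenyl)-4-oxo-4H-chromen-3-yl hydrogen sulfate
Conditions: H2 (1 atm), Pd/C (10%), THF/MeOH, rt; then sulfonic acid resin (H+ form), 0 °C, under argon
Reagents that add atoms: none
Why: Catalytic hydrogenolysis of the four benzyl ethers over palladium on carbon, under which aryl sulfate esters and the flavonol C2=C3 bond are known to persist.

**Compound list**

1 | 4-(benzyloxy)benzaldehyde | O=Cc1ccc(OCc2ccccc2)cc1 | starting material
2 | diethyl {2-[methoxy(methyl)amino]-2-oxoethyl}phosphonate | CCOP(=O)(OCC)CC(=O)N(C)OC | starting material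
3 | (2E)-3-[4-(benzyloxy)phenyl]-N-methoxy-N-methylprop-2-enamide | CON(C)C(=O)/C=C/c1ccc(OCc2ccccc2)cc1 | intermediate
4 | ethyl 4-(benzyloxy)-3-oxobutanoate | CCOC(=O)CC(=O)COCc1ccccc1 | starting material
5 | N-methoxy-N-methylacetamide | CON(C)C(C)=O | starting material
6 | ethyl 4-(benzyloxy)-3,5-dioxohexanoate (racemic) | CCOC(=O)CC(=O)C(OCc1ccccc1)C(C)=O | intermediate
7 | ethyl (8E)-4-(benzyloxy)-9-[4-(benzyloxy)phenyl]-3,5,7-trioxonon-8-enoate (racemic) | CCOC(=O)CC(=O)C(OCc1ccccc1)C(=O)CC(=O)/C=C/c1ccc(OCc2ccccc2)cc1 | intermediate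
8 | 4-(benzyloxy)-2-{(2E)-3-[4-(benzyloxy)phenyl]prop-2-enoyl}cyclohexane-1,3,5-trione (stereoisomer mixture) | O=C(/C=C/c1ccc(OCc2ccccc2)cc1)C1C(=O)CC(=O)C(OCc2ccccc2)C1=O | intermediate (not isolated)
9 | (2E)-1-[3-(benzyloxy)-2,4,6-trihydroxyphenyl]-3-[4-(benzyloxy)phenyl]prop-2-en-1-one | O=C(/C=C/c1ccc(OCc2ccccc2)cc1)c1c(O)cc(O)c(OCc2ccccc2)c1O | intermediate
10 | (2E)-1-[3-(benzyloxy)-2-hydroxy-4,6-bis(methoxymethoxy)phenyl]-3-[4-(benzyloxy)phenyl]prop-2-en-1-one | O=C(/C=C/c1ccc(OCc2ccccc2)cc1)c1c(OCOC)cc(OCOC)c(OCc2ccccc2)c1O | intermediate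
11 | (2E)-1-[2,3-bis(benzyloxy)-4,6-bis(methoxymethoxy)phenyl]-3-[4-(benzyloxy)phenyl]prop-2-en-1-one | O=C(/C=C/c1ccc(OCc2ccccc2)cc1)c1c(OCOC)cc(OCOC)c(OCc2ccccc2)c1OCc1ccccc1 | intermediate
12 | (2E)-1-[2,3-bis(benzyloxy)-4,6-dihydroxyphenyl]-3-[4-(benzyloxy)phenyl]prop-2-en-1-one | O=C(/C=C/c1ccc(OCc2ccccc2)cc1)c1c(O)cc(O)c(OCc2ccccc2)c1OCc1ccccc1 | intermediate
13 | (2E)-1-[2,3,4-tris(benzyloxy)-6-hydroxyphenyl]-3-[4-(benzyloxy)phenyl]prop-2-en-1-one | O=C(/C=C/c1ccc(OCc2ccccc2)cc1)c1c(O)cc(OCc2ccccc2)c(OCc2ccccc2)c1OCc1ccccc1 | intermediate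
14 | 5,6,7-tris(benzyloxy)-2-[4-(benzyloxy)phenyl]-4H-chromen-4-one | O=c1cc(-c2ccc(OCc3ccccc3)cc2)oc2cc(OCc3ccccc3)c(OCc3ccccc3)c(OCc3ccccc3)c12 | intermediate
15 | 5,6,7-tris(benzyloxy)-2-[4-(benzyloxy)phenyl]-2,3-epoxy-2,3-dihydro-4H-chromen-4-one (racemic; the three-membered ring fixes the relative configuration) | O=C1C2OC2(c2ccc(OCc3ccccc3)cc2)Oc2cc(OCc3ccccc3)c(OCc3ccccc3)c(OCc3ccccc3)c21 | intermediate (not isolated)
16 | 5,6,7-tris(benzyloxy)-2-[4-(benzyloxy)phenyl]-3-hydroxy-4H-chromen-4-one | O=c1c(O)c(-c2ccc(OCc3ccccc3)cc2)oc2cc(OCc3ccccc3)c(OCc3ccccc3)c(OCc3ccccc3)c12 | intermediate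
17 | 5,6,7-tris(benzyloxy)-2-[4-(benzyloxy)phenyl]-4-oxo-4H-chromen-3-yl hydrogen sulfate | O=c1c(OS(=O)(=O)O)c(-c2ccc(OCc3ccccc3)cc2)oc2cc(OCc3ccccc3)c(OCc3ccccc3)c(OCc3ccccc3)c12 | intermediate
18 | 5,6,7-trihydroxy-2-(4-hydroxyphenyl)-4-oxo-4H-chromen-3-yl hydrogen sulfate (6-hydroxykaempferol 3-O-sulfate) | O=c1c(OS(=O)(=O)O)c(-c2ccc(O)cc2)oc2cc(O)c(O)c(O)c12 | target

**Step count**

Total: 12 steps. Longest linear sequence: 11 steps (steps 2 to 12, from 4 to 18); step 1 is a one-step side branch.

**Steps most likely to fail**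

Step 4. The chain may fold the other way (aldol closure of C2 onto the C7 carbonyl, or lactonisation through the C5 enol oxygen), or methoxide may cleave the 2-alkoxy-1,3-diketone by retro-Claisen fragmentation before ring closure. The fallback uses only known reactions and takes ring A from an arene; it sets out from aldehyde 1 and comes back to the route at chalcone 13. Commercial 1-(2,4,6-trihydroxyphenyl)ethanone would be dibenzylated (BnBr, K2CO3, acetone) to 1-[2,4-bis(benzyloxy)-6-hydroxyphenyl]ethanone F1. Elbs persulfate oxidation (K2S2O8, aq KOH, pyridine) should place an oxygen para to the free phenol as potassium 3-acetyl-2,6-bis(benzyloxy)-4-hydroxyphenyl sulfate F2, and hydrolysis with dilute HCl gives 1-[2,4-bis(benzyloxy)-3,6-dihydroxyphenyl]ethanone F3. Benzylation of its non-chelated hydroxyl gives 1-[2,3,4-tris(benzyloxy)-6-hydroxyphenyl]ethanone F4, and Claisen–Schmidt condensation of F4 with 1 (KOH, EtOH) gives 13, from which steps 9 to 12 follow unchanged.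

Step 3. The trianion may form incompletely, may deprotonate or add in conjugate fashion to the cinnamoyl amide, or the triketo ester may cyclise during work-up. The fallback replaces acyl substitution by addition and oxidation; it sets out from 6 (with amide 3 as the aldehyde source) and comes back at 7. Amide 3 would be reduced with (i-Bu)2AlH at −78 °C to (2E)-3-[4-(benzyloxy)phenyl]prop-2-enal F5. The trianion of 6 should add 1,2 to this aldehyde (polyanion aldol addition) to give ethyl (8E)-4-(benzyloxy)-9-[4-(benzyloxy)phenyl]-7-hydroxy-3,5-dioxonon-8-enoate F6 (diastereomer mixture), and MnO2 oxidation of the allylic alcohol returns to 7.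

Step 5. The small chloromethyl ether may discriminate poorly between the two chelated ortho hydroxyls, or the unprotected chalcone may close by oxa-Michael addition before it is etherified. The fallback separates the hydroxyls stepwise with a bulky silyl group and a neutral benzylation; it sets out from 9 and comes back at 13, which also makes steps 6 to 8 unnecessary. One equivalent of BnBr with K2CO3 should give (2E)-1-[3,4-bis(benzyloxy)-2,6-dihydroxyphenyl]-3-[4-(benzyloxy)phenyl]prop-2-en-1-one F7. tert-Butyldimethylsilyl triflate and 2,6-lutidine at −78 °C should silylate the open 6'-hydroxyl to give (2E)-1-[3,4-bis(benzyloxy)-6-{[tert-butyl(dimethyl)silyl]oxy}-2-hydroxyphenyl]-3-[4-(benzyloxy)phenyl]prop-2-en-1-one F8. Mitsunobu benzylation of the flanked 2'-hydroxyl (BnOH, PPh3, diisopropyl azodicarboxylate) gives (2E)-1-[2,3,4-tris(benzyloxy)-6-{[tert-butyl(dimethyl)silyl]oxy}phenyl]-3-[4-(benzyloxy)phenyl]prop-2-en-1-one F9, and (n-Bu)4NF buffered with AcOH removes the silyl group to give 13.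

**Further compounds**

F1 | step 4 | 1-[2,4-bis(benzyloxy)-6-hydroxyphenyl]ethanone | CC(=O)c1c(O)cc(OCc2ccccc2)cc1OCc1ccccc1
F2 | step 4 | potassium 3-acetyl-2,6-bis(benzyloxy)-4-hydroxyphenyl sulfate | CC(=O)c1c(O)cc(OCc2ccccc2)c(OS(=O)(=O)[O-])c1OCc1ccccc1.[K+]
F3 | step 4 | 1-[2,4-bis(benzyloxy)-3,6-dihydroxyphenyl]ethanone | CC(=O)c1c(O)cc(OCc2ccccc2)c(O)c1OCc1ccccc1
F4 | step 4 | 1-[2,3,4-tris(benzyloxy)-6-hydroxyphenyl]ethanone | CC(=O)c1c(O)cc(OCc2ccccc2)c(OCc2ccccc2)c1OCc1ccccc1
F5 | step 3 | (2E)-3-[4-(benzyloxy)phenyl]prop-2-enal | O=C/C=C/c1ccc(OCc2ccccc2)cc1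
F6 | step 3 | ethyl (8E)-4-(benzyloxy)-9-[4-(benzyloxy)phenyl]-7-hydroxy-3,5-dioxonon-8-enoate (diastereomer mixture) | CCOC(=O)CC(=O)C(OCc1ccccc1)C(=O)CC(O)/C=C/c1ccc(OCc2ccccc2)cc1
F7 | step 5 | (2E)-1-[3,4-bis(benzyloxy)-2,6-dihydroxyphenyl]-3-[4-(benzyloxy)phenyl]prop-2-en-1-one | O=C(/C=C/c1ccc(OCc2ccccc2)cc1)c1c(O)cc(OCc2ccccc2)c(OCc2ccccc2)c1O
F8 | step 5 | (2E)-1-[3,4-bis(benzyloxy)-6-{[tert-butyl(dimethyl)silyl]oxy}-2-hydroxyphenyl]-3-[4-(benzyloxy)phenyl]prop-2-en-1-one | O=C(/C=C/c1ccc(OCc2ccccc2)cc1)c1c(O[Si](C)(C)C(C)(C)C)cc(OCc2ccccc2)c(OCc2ccccc2)c1O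
F9 | step 5 | (2E)-1-[2,3,4-tris(benzyloxy)-6-{[tert-butyl(dimethyl)silyl]oxy}phenyl]-3-[4-(benzyloxy)phenyl]prop-2-en-1-one | O=C(/C=C/c1ccc(OCc2ccccc2)cc1)c1c(O[Si](C)(C)C(C)(C)C)cc(OCc2ccccc2)c(OCc2ccccc2)c1OCc1ccccc1
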